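The runs were generated by integration on assumed constants; noise was put on by code.

A chemist handed the red flask has these runs and conditions to go on, and these questions to answer:

| flask | substrate | free catalyst | time |
|---|---|---|---|
| ochre | 0.500 M | 0.00500 M |  |
| teal | 0.500 M | 0.0150 M |  |
| violet | 1.50 M | 0.00500 M |  |
| red | 1.20 M | 0.00500 M | 67 min |

- ochre run (time / min: [product] / M): 8.4: 0.123; 17: 0.207; 25: 0.250; 34: 0.290; 42: 0.307; 50: 0.318; 59: 0.333; 67: 0.341
- teal run (time / min: [product] / M): 8.4: 0.212; 17: 0.327; 25: 0.381; 34: 0.423; 42: 0.442; 50: 0.456; 59: 0.467; 67: 0.476
- violet run (time / min: [product] / M): 8.4: 0.364; 17: 0.581; 25: 0.714; 34: 0.819; 42: 0.878; 50: 0.912; 59: 0.952; 67: 0.976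

(scatter of a reading: 0.003 M)

- Overall: substrate -> product, with free catalyst as catalyst.
- Constant volume, constant temperature.
- A reading of a species includes what of it is bound.
- An order is taken over about fifteen percent of the charge, up and down.

1. order of the initial rate in [substrate], near the charge of the ochre run, the rate being that where two percent of its substrate are product (one fixed amount of product, the same in the runs compared)
2. order of the initial rate in [free catalyst], near the charge of the ochre run, the rate being that where two percent of its substrate are product
3. product in the red run at 67 min, as a share of the substrate charged

**The clock.** For each flask we take the log-share, ln(charge/(charge − product)), a pseudo-first-order clock whose rate is the rate of product formation divided by the substrate left. The log-share at 67 min in the violet run divided by that in the ochre run is the clock ratio 0.918, in which any time course shared by the two flasks drops out.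

**The main step.** With substrate turning to product at a steady rate constant, the ratio would be 1. The ochre run's first reading gives 0.0336 min⁻¹, so the red run would reach 89.5%. The first readings support first order: at 8.4 min the violet run holds 2.96 times the product of the ochre run, an order of 0.988 in substrate, read across the whole span of the two charges.

**A falling clock.** The ochre clock reads 1.15 at 67 min, less than the 2.25 of a steady clock, so the rate constant falls with time. Were this the same in every charge, the red run would match the ochre run's 68.2%. At 8.4 min the log-share of the teal run is 1.95 times that of the ochre run, which gives a catalyst order of 0.610, read across the whole span of the two charges.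

**The charge.** The violet-to-ochre ratio reads 0.984 at 8.4 min and falls to 0.918 at 67 min. Taken in a straight line with charge, this gives the red run a ratio of 0.943, a log-share of 1.08 and a share of 66.0%.

**The forecast.** The forecast, reasoning “so the catalyst is dying”, gave 0.95 and 0.61 for the orders and 66% for the red run, its substrate order being lower than our 0.988.

**The result.** The red run gives 65.8% at 67 min, with orders 1.0 in substrate and 0.59 in free catalyst, from these steps:

    2 free catalyst ⇌ catalyst dimer, settled at all times (1000 M⁻¹)
    free catalyst + substrate → product + free catalyst (28.26 M⁻¹ min⁻¹)
    free catalyst + product ⇌ catalyst-product complex, settled at all times (2.060 M⁻¹)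
    free catalyst → spent catalyst (0.1200 min⁻¹)

The joining of free catalyst and product moves the readings by 12 in units of the scatter, root mean square. The red run's clock ratio comes to 0.933, beside our 0.943. In the teal run, the clock ratio to the ochre run goes from 1.95 at 8.4 min to 2.65 at 67 min.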